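**Retrosynthetic overview**

1. Target ⇐ SN2 acetolysis of a 6,7‑β‑epoxide (gives 6α‑OAc / 7β‑OH), after acetylation of the two macrocyclic carbinols.
2. 11‑Membered ring ⇐ ring contraction of a 12‑membered cyclic alkenyl‑boronate complex: 1,2‑shift of C6′ from boron to C7′ (macrocyclising Zweifel olefination) forms C7′–C6′ and the exo‑methylene.
3. Seco compound ⇐ asymmetric Ni/Cr coupling of the C5 enol triflate of the hydrindane with a C6 aldehyde bearing an α‑silyloxy boronic ester (C3′ by Cu‑catalysed conjugate addition, C6′ by Cu‑catalysed aldehyde borylation).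
4. cis‑Hydrindane ⇐ Cu‑catalysed desymmetrising silylative cyclisation of an allene‑tethered 4‑methylcyclohexa‑2,5‑dienone (sets C3, C3a, C7a), then C4 methylation, β‑epoxidation, enol triflation; the dienone comes from p‑cresol.
5. Ring order: six‑membered ring (dearomatised p‑cresol) → five‑membered ring → eleven‑membered ring (by contraction of the twelve‑membered boracycle).

Assumption and conventions (one line): core locants are those of 1H‑indene (C7a carries the angular methyl); chain carbons are counted from the core as C1′ (on C5) to C6′, C7′ is the methylene‑bearing carbon bonded to C3; β is the face of the 7a‑methyl (H‑3, H‑3a and 7a‑CH3 stay β from the first bicycle to the target, so descriptor changes there are CIP priority changes only); in every catalytic asymmetric step the ligand enantiomer that gives the drawn configuration is used.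

**Step 1**
Reactants: 1 4-methylphenol (p-cresol); 2 allyltrimethylsilane
Product: 3 4-allyl-4-methylcyclohexa-2,5-dien-1-one
Conditions: PhI(OAc)2 (1.1 equiv), 2 (3 equiv), (CF3)2CHOH/CH2Cl2, −20 → 0 °C
Reagents that add atoms: none
Why: Hypervalent‑iodine oxidation gives a phenoxenium ion that the allylsilane captures at the para carbon (oxidative dearomatising Hosomi–Sakurai allylation), creating the quaternary but not yet stereogenic future C7a.

**Step 2**
Reactants: 3 4-allyl-4-methylcyclohexa-2,5-dien-1-one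
Product: 4 3-(1-methyl-4-oxocyclohexa-2,5-dien-1-yl)propanal
Conditions: PdCl2(PhCN)2 (10 mol%), CuCl2·2H2O (10 mol%), AgNO2 (5 mol%), O2 (1 atm), t-BuOH/MeNO2 15:1, rt
Reagents that add atoms: dioxygen (O=O)
Why: Nitrite‑modified (aldehyde‑selective) Tsuji–Wacker oxidation puts oxygen on the terminal carbon of the unbiased allyl group, while the electron‑poor dienone alkenes do not compete for Pd(II).

**Step 3**
Reactants: 4 3-(1-methyl-4-oxocyclohexa-2,5-dien-1-yl)propanal
Product: 5 4-(but-3-yn-1-yl)-4-methylcyclohexa-2,5-dien-1-one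
Conditions: dimethyl (1-diazo-2-oxopropyl)phosphonate, K2CO3, MeOH, 0 °C → rt
Reagents that add atoms: dimethyl (1-diazo-2-oxopropyl)phosphonate (CC(=O)C(=[N+]=[N-])P(=O)(OC)OC)
Why: Seyferth–Gilbert homologation with the Bestmann–Ohira reagent converts the aldehyde into the terminal alkyne under carbonate conditions that the non‑enolisable dienone tolerates.

**Step 4**
Reactants: 5 4-(but-3-yn-1-yl)-4-methylcyclohexa-2,5-dien-1-one
Product: 7 4-methyl-4-(penta-3,4-dien-1-yl)cyclohexa-2,5-dien-1-one, via Mannich base 6 (not isolated)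
Conditions: (CH2O)n, Cy2NH, CuI (0.5 equiv), 1,4-dioxane, 100 °C
Reagents that add atoms: formaldehyde as paraformaldehyde (C=O)
Why: Crabbé–Ma allenation, in which Cu‑mediated Mannich coupling gives the propargylic amine and its 1,5‑hydride shift/β‑elimination releases the terminal allene.

**Step 5**
Reactants: 7 4-methyl-4-(penta-3,4-dien-1-yl)cyclohexa-2,5-dien-1-one
Product: 8 (3R,3aR,7aR)-3-[1-(dimethylphenylsilyl)ethenyl]-7a-methyl-1,2,3,3a,4,7a-hexahydro-5H-inden-5-one
Conditions: CuCl (5 mol%), (R,R)-Ph-BPE (6 mol%), NaOt-Bu (10 mol%), PhMe2Si–Bpin (1.2 equiv), MeOH (2 equiv), THF, 0 °C → rt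
Reagents that add atoms: (dimethylphenylsilyl)boronic acid pinacol ester (C[Si](C)(c1ccccc1)B1OC(C)(C)C(C)(C)O1)
Why: Cu‑catalysed desymmetrising silylative cyclisation, in which silylcupration of the allene (Si on the central carbon) gives a 2‑silylallylcopper that adds through its γ‑carbon to one enantiotopic enone; the ligand selects the enone (C7a, C3a), the tether enforces cis fusion, and the closed Cu‑bridged transition state puts the vinylsilane on the α face (H‑3 cis to H‑3a).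

**Step 6**
Reactants: 8 (3R,3aR,7aR)-3-[1-(dimethylphenylsilyl)ethenyl]-7a-methyl-1,2,3,3a,4,7a-hexahydro-5H-inden-5-one
Product: 9 (3R,3aR,7aR)-3-[1-(dimethylphenylsilyl)ethenyl]-4,7a-dimethyl-1,2,3,3a,4,7a-hexahydro-5H-inden-5-one (C4 epimers)
Conditions: LDA (1.1 equiv), THF, −78 °C; MeI, −78 → −40 °C
Reagents that add atoms: iodomethane (CI)
Why: Kinetic enolate alkylation at C4, the only sp3 α‑position of the enone; the C4 configuration is irrelevant because C4 becomes sp2 in step 8.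

**Step 7**
Reactants: 9 (3R,3aR,7aR)-3-[1-(dimethylphenylsilyl)ethenyl]-4,7a-dimethyl-1,2,3,3a,4,7a-hexahydro-5H-inden-5-one (C4 epimers)
Product: 10 (3R,3aR,6R,7R,7aS)-3-[1-(dimethylphenylsilyl)ethenyl]-6,7-epoxy-4,7a-dimethyloctahydro-5H-inden-5-one (β-epoxide; C4 epimers)
Conditions: 30% aq. H2O2, NaOH (cat.), MeOH, 0 °C
Reagents that add atoms: hydrogen peroxide (OO)
Why: Weitz–Scheffer nucleophilic epoxidation, in which hydroperoxide adds axially to C7 from the convex β face, anti to the pseudo‑axial C1 methylene of the fused cyclopentane, so the epoxide is syn to the 7a‑methyl.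

**Step 8**
Reactants: 10 (3R,3aR,6R,7R,7aS)-3-[1-(dimethylphenylsilyl)ethenyl]-6,7-epoxy-4,7a-dimethyloctahydro-5H-inden-5-one (β-epoxide; C4 epimers)
Product: 11 (3R,3aR,6R,7R,7aS)-3-[1-(dimethylphenylsilyl)ethenyl]-6,7-epoxy-4,7a-dimethyl-2,3,3a,6,7,7a-hexahydro-1H-inden-5-yl trifluoromethanesulfonate
Conditions: KHMDS, THF, −78 °C; PhNTf2, −78 → 0 °C
Reagents that add atoms: N-phenylbis(trifluoromethanesulfonimide) (O=S(=O)(N(c1ccccc1)S(=O)(=O)C(F)(F)F)C(F)(F)F)
Why: C4–H is the only enolisable α‑hydrogen (C6 is an oxirane carbon), so one enolate forms and is O‑triflated to the tetrasubstituted enol triflate.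

**Step 9**
Reactants: 12 methyl (E)-but-2-enoate (methyl crotonate); 13 2-(2-bromoethyl)-1,3-dioxolane
Product: 15 methyl (3S)-5-(1,3-dioxolan-2-yl)-3-methylpentanoate, via Grignard reagent 14 (not isolated)
Conditions: 13, Mg, THF, rt; then 12, CuI (2 mol%), (R)-Tol-BINAP (3 mol%), t-BuOMe, −40 °C; 1 M HCl quench
Reagents that add atoms: none
Why: Cu/Tol‑BINAP‑catalysed asymmetric conjugate addition of the Grignard reagent to the enoate sets C3 (S) under ligand control.

**Step 10**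
Reactants: 15 methyl (3S)-5-(1,3-dioxolan-2-yl)-3-methylpentanoate
Product: 16 methyl (3S)-3-methyl-6-oxohexanoate
Conditions: 1 M aq. HCl/THF 1:3, rt
Reagents that add atoms: water (O)
Why: Acid‑catalysed acetal hydrolysis frees the aldehyde without touching the methyl ester or the remote stereocentre.

**Step 11**
Reactants: 16 methyl (3S)-3-methyl-6-oxohexanoate
Product: 18 methyl (3S,6S)-6-(tert-butyldimethylsilyloxy)-3-methyl-6-(4,4,5,5-tetramethyl-1,3,2-dioxaborolan-2-yl)hexanoate, via α-hydroxy boronate 17 (not isolated)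
Conditions: B2pin2, CuCl (5 mol%), (R)-DTBM-SEGPHOS (5 mol%), KOt-Bu (10 mol%), MeOH (2 equiv), THF, 0 °C; then imidazole, TBSCl, DMF, 0 °C → rt
Reagents that add atoms: bis(pinacolato)diboron (CC1(C)OB(OC1(C)C)B1OC(C)(C)C(C)(C)O1); tert-butyldimethylsilyl chloride (CC(C)(C)[Si](C)(C)Cl)
Why: Cu(I)‑catalysed enantioselective 1,2‑borylation of the aldehyde sets C6 (S) under ligand control, and in situ O‑silylation gives a configurationally stable α‑silyloxy boronic ester, the ester being inert to borylcopper.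

**Step 12**
Reactants: 18 methyl (3S,6S)-6-(tert-butyldimethylsilyloxy)-3-methyl-6-(4,4,5,5-tetramethyl-1,3,2-dioxaborolan-2-yl)hexanoate
Product: 19 (3S,6S)-6-(tert-butyldimethylsilyloxy)-3-methyl-6-(4,4,5,5-tetramethyl-1,3,2-dioxaborolan-2-yl)hexanal
Conditions: DIBAL-H (1.05 equiv), CH2Cl2, −78 °C; aq. Rochelle salt
Reagents that add atoms: none
Why: Partial ester reduction, in which the tetrahedral aluminium hemiacetal is stable at −78 °C and releases the aldehyde only on work‑up; boronate and silyl ether are inert.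

**Step 13**
Reactants: 11 (3R,3aR,6R,7R,7aS)-3-[1-(dimethylphenylsilyl)ethenyl]-6,7-epoxy-4,7a-dimethyl-2,3,3a,6,7,7a-hexahydro-1H-inden-5-yl trifluoromethanesulfonate; 19 (3S,6S)-6-(tert-butyldimethylsilyloxy)-3-methyl-6-(4,4,5,5-tetramethyl-1,3,2-dioxaborolan-2-yl)hexanal
Product: 20 (3R,3aS,6S,7R,7aS)-5-[(1S,3S,6S)-6-(tert-butyldimethylsilyloxy)-3-methyl-6-(pinacolboryl)-1-(triethylsilyloxy)hexyl]-3-[1-(dimethylphenylsilyl)ethenyl]-6,7-epoxy-4,7a-dimethyl-2,3,3a,6,7,7a-hexahydro-1H-indene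
Conditions: CrCl2 (20 mol%), chiral sulfonamide (Kishi) ligand (22 mol%), NiCl2·DMP (2 mol%), Mn, LiCl, TESCl, proton sponge, MeCN, rt
Reagents that add atoms: chlorotriethylsilane (CC[Si](CC)(CC)Cl)
Why: Catalytic asymmetric Nozaki–Hiyama–Kishi coupling, in which Ni inserts into the enol triflate, the alkenylchromium adds only to the aldehyde with the ligand setting C1′ (S), and TESCl releases the product as its silyl ether; vinylsilane, boronate and epoxide are spectators.

**Step 14**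
Reactants: 20 (seco vinylsilane from step 13)
Product: 21 (3R,3aS,6S,7R,7aS)-5-[(1S,3S,6S)-6-(tert-butyldimethylsilyloxy)-3-methyl-6-(pinacolboryl)-1-(triethylsilyloxy)hexyl]-3-(1-iodoethenyl)-6,7-epoxy-4,7a-dimethyl-2,3,3a,6,7,7a-hexahydro-1H-indene
Conditions: NIS (1.3 equiv), 2,6-lutidine, (CF3)2CHOH/CH2Cl2, 0 °C
Reagents that add atoms: N-iodosuccinimide (O=C1CCC(=O)N1I)
Why: Electrophilic ipso‑iododesilylation replaces silicon by iodine on the 1,1‑disubstituted alkene, and the buffered medium spares the vinyl epoxide, silyl ethers and alkyl boronate.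

**Step 15**
Reactants: 21 (seco alkenyl iodide from step 14)
Product: 25 (3R,3aS,6S,7R,7aS,1′S,3′S,6′R)-macrocycle in which C5 and C3 are bridged by C1′–C7′ (11-membered ring) with 7′-methylene 6′-OTBS 1′-OTES 3′-methyl and the 6,7-β-epoxide, via alkenyllithium 22 (not isolated), via cyclic boronate complex 23 (not isolated), via β-iodo boronic ester 24 (not isolated)
Conditions: t-BuLi (2.1 equiv), THF/Et2O (1 mM), −95 → −78 °C; I2 (1.2 equiv), THF, −78 °C; NaOMe, MeOH, −78 → 0 °C
Reagents that add atoms: none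
Why: Proposed new method: a ring‑contractive macrocyclising Zweifel olefination, in which I/Li exchange gives the alkenyllithium that adds intramolecularly to the boronic ester to form a 12‑membered cyclic boronate complex; iodine then forms an iodonium ion at the exo‑alkene and triggers a stereoretentive 1,2‑shift of the C6′ α‑silyloxyalkyl group from boron to C7′, which expels boron from the ring (12‑membered boracycle → 11‑membered carbocycle) and, after methoxide‑induced anti elimination of I/Bpin, leaves the exo‑methylene; this forms the C7′–C6′ bond and the macrocycle and carries the C6′ configuration over unchanged; the closest known reactions are the intermolecular Zweifel olefination and the formation of 4–6‑membered cyclic boronate complexes from iodoalkyl boronic esters with t‑BuLi, whereas a macrocyclic boronate complex and its ring contraction have not been shown.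

**Step 16**
Reactants: 25 (macrocyclic bis-silyl ether from step 15)
Product: 27 (3R,3aS,6S,7R,7aS,1′S,3′S,6′R)-macrocycle with 1′-OAc 6′-OAc 7′-methylene and the 6,7-β-epoxide, via diol 26 (not isolated)
Conditions: TBAF, THF, 0 °C → rt; then Et3N, DMAP (cat.), Ac2O, rt
Reagents that add atoms: acetic anhydride (CC(=O)OC(C)=O)
Why: Fluoride cleaves both silyl ethers and the two allylic alcohols are acetylated in the same pot (DMAP‑catalysed acylation), the epoxide being inert to both reagents.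

**Step 17**
Reactants: 27 (diacetate epoxide from step 16)
Product: 28 CNP0318778.1 (3R,3aS,6R,7R,7aS,1′S,3′S,6′R)-6,1′,6′-triacetoxy-7-hydroxy macrocycle (target)
Conditions: CsOAc (2 equiv), AcOH (10 equiv), DMF, 60 °C
Reagents that add atoms: acetic acid (CC(=O)O)
Why: Acetate opens the vinyl epoxide by SN2 attack at the allylic C6 from the α face (trans‑diaxial, Fürst–Plattner), giving 6α‑OAc/7β‑OH with inversion at C6 and leaving the neopentyl 7‑OH free.

**Compound list**

1 | 4-methylphenol (p-cresol) | Cc1ccc(O)cc1 | starting material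
2 | allyltrimethylsilane | C=CC[Si](C)(C)C | starting material
3 | 4-allyl-4-methylcyclohexa-2,5-dien-1-one | C=CCC1(C)C=CC(=O)C=C1 | intermediate
4 | 3-(1-methyl-4-oxocyclohexa-2,5-dien-1-yl)propanal | O=CCCC1(C)C=CC(=O)C=C1 | intermediate
5 | 4-(but-3-yn-1-yl)-4-methylcyclohexa-2,5-dien-1-one | C#CCCC1(C)C=CC(=O)C=C1 | intermediate
6 | 4-[5-(dicyclohexylamino)pent-3-yn-1-yl]-4-methylcyclohexa-2,5-dien-1-one (Mannich base) | O=C1C=CC(C)(CCC#CCN(C2CCCCC2)C2CCCCC2)C=C1 | intermediate (not isolated)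
7 | 4-methyl-4-(penta-3,4-dien-1-yl)cyclohexa-2,5-dien-1-one | C=C=CCCC1(C)C=CC(=O)C=C1 | intermediate
8 | (3R,3aR,7aR)-3-[1-(dimethylphenylsilyl)ethenyl]-7a-methyl-1,2,3,3a,4,7a-hexahydro-5H-inden-5-one (cis-fused; H-3, H-3a, 7a-Me β) | C=C([Si](C)(C)c1ccccc1)[C@@H]1CC[C@]2(C)C=CC(=O)C[C@H]12 | intermediate
9 | (3R,3aR,7aR)-3-[1-(dimethylphenylsilyl)ethenyl]-4,7a-dimethyl-1,2,3,3a,4,7a-hexahydro-5H-inden-5-one (C4 epimers) | C=C([Si](C)(C)c1ccccc1)[C@@H]1CC[C@]2(C)C=CC(=O)C(C)[C@H]12 | intermediate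
10 | (3R,3aR,6R,7R,7aS)-3-[1-(dimethylphenylsilyl)ethenyl]-6,7-epoxy-4,7a-dimethyloctahydro-5H-inden-5-one (β-epoxide; C4 epimers) | C=C([Si](C)(C)c1ccccc1)[C@@H]1CC[C@]2(C)[C@H]3O[C@H]3C(=O)C(C)[C@H]12 | intermediate
11 | (3R,3aR,6R,7R,7aS)-3-[1-(dimethylphenylsilyl)ethenyl]-6,7-epoxy-4,7a-dimethyl-2,3,3a,6,7,7a-hexahydro-1H-inden-5-yl trifluoromethanesulfonate | C=C([Si](C)(C)c1ccccc1)[C@@H]1CC[C@]2(C)[C@H]3O[C@H]3C(OS(=O)(=O)C(F)(F)F)=C(C)[C@H]12 | intermediate
12 | methyl (E)-but-2-enoate (methyl crotonate) | C/C=C/C(=O)OC | starting material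
13 | 2-(2-bromoethyl)-1,3-dioxolane | BrCCC1OCCO1 | starting material
14 | [2-(1,3-dioxolan-2-yl)ethyl]magnesium bromide | Br[Mg]CCC1OCCO1 | intermediate (not isolated)
15 | methyl (3S)-5-(1,3-dioxolan-2-yl)-3-methylpentanoate | COC(=O)C[C@@H](C)CCC1OCCO1 | intermediate
16 | methyl (3S)-3-methyl-6-oxohexanoate | COC(=O)C[C@@H](C)CCC=O | intermediate
17 | methyl (3S,6S)-6-hydroxy-3-methyl-6-(4,4,5,5-tetramethyl-1,3,2-dioxaborolan-2-yl)hexanoate | COC(=O)C[C@@H](C)CC[C@@H](O)B1OC(C)(C)C(C)(C)O1 | intermediate (not isolated)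
18 | methyl (3S,6S)-6-(tert-butyldimethylsilyloxy)-3-methyl-6-(4,4,5,5-tetramethyl-1,3,2-dioxaborolan-2-yl)hexanoate | COC(=O)C[C@@H](C)CC[C@@H](O[Si](C)(C)C(C)(C)C)B1OC(C)(C)C(C)(C)O1 | intermediate
19 | (3S,6S)-6-(tert-butyldimethylsilyloxy)-3-methyl-6-(4,4,5,5-tetramethyl-1,3,2-dioxaborolan-2-yl)hexanal | O=CC[C@@H](C)CC[C@@H](O[Si](C)(C)C(C)(C)C)B1OC(C)(C)C(C)(C)O1 | intermediate
20 | (3R,3aS,6S,7R,7aS)-5-[(1S,3S,6S)-6-(tert-butyldimethylsilyloxy)-3-methyl-6-(pinacolboryl)-1-(triethylsilyloxy)hexyl]-3-[1-(dimethylphenylsilyl)ethenyl]-6,7-epoxy-4,7a-dimethyl-2,3,3a,6,7,7a-hexahydro-1H-indene | C=C([Si](C)(C)c1ccccc1)[C@@H]1CC[C@]2(C)[C@H]3O[C@H]3C([C@@H](O[Si](CC)(CC)CC)C[C@@H](C)CC[C@@H](O[Si](C)(C)C(C)(C)C)B3OC(C)(C)C(C)(C)O3)=C(C)[C@H]12 | intermediate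
21 | 3-(1-iodoethenyl) analogue of 20 (same configuration) | C=C(I)[C@@H]1CC[C@]2(C)[C@H]3O[C@H]3C([C@@H](O[Si](CC)(CC)CC)C[C@@H](C)CC[C@@H](O[Si](C)(C)C(C)(C)C)B3OC(C)(C)C(C)(C)O3)=C(C)[C@H]12 | intermediate
22 | 3-(1-lithioethenyl) analogue of 21 (alkenyllithium) | [Li]C(=C)[C@@H]1CC[C@]2(C)[C@H]3O[C@H]3C([C@@H](O[Si](CC)(CC)CC)C[C@@H](C)CC[C@@H](O[Si](C)(C)C(C)(C)C)B3OC(C)(C)C(C)(C)O3)=C(C)[C@H]12 | intermediate (not isolated)
23 | lithium 12-membered cyclic boronate complex (pinacolato boron bonded to C7′ and C6′) | C=C1[B-]4(OC(C)(C)C(C)(C)O4)[C@H](O[Si](C)(C)C(C)(C)C)CC[C@H](C)C[C@H](O[Si](CC)(CC)CC)C2=C(C)[C@@H]3[C@H]1CC[C@]3(C)[C@H]5O[C@@H]25.[Li+] | intermediate (not isolated)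
24 | 11-membered β-iodo boronic ester (C7′ carries Bpin and CH2I; C7′ configuration transient) | ICC1(B4OC(C)(C)C(C)(C)O4)[C@H](O[Si](C)(C)C(C)(C)C)CC[C@H](C)C[C@H](O[Si](CC)(CC)CC)C2=C(C)[C@@H]3[C@H]1CC[C@]3(C)[C@H]5O[C@@H]25 | intermediate (not isolated)
25 | (3R,3aS,6S,7R,7aS,1′S,3′S,6′R)-macrocycle: C5 and C3 bridged by C1′–C7′; 7′-methylene; 6′-OTBS; 1′-OTES; 3′-methyl; 6,7-β-epoxide | C=C1[C@H](O[Si](C)(C)C(C)(C)C)CC[C@H](C)C[C@H](O[Si](CC)(CC)CC)C2=C(C)[C@@H]3[C@H]1CC[C@]3(C)[C@H]4O[C@@H]24 | intermediate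
26 | 1′,6′-diol of 25 (same configuration) | C=C1[C@H](O)CC[C@H](C)C[C@H](O)C2=C(C)[C@@H]3[C@H]1CC[C@]3(C)[C@H]4O[C@@H]24 | intermediate (not isolated)
27 | 1′,6′-diacetate of 26 (6,7-β-epoxide retained) | C=C1[C@H](OC(C)=O)CC[C@H](C)C[C@H](OC(C)=O)C2=C(C)[C@@H]3[C@H]1CC[C@]3(C)[C@H]4O[C@@H]24 | intermediate
28 | CNP0318778.1: (3R,3aS,6R,7R,7aS,1′S,3′S,6′R)-6,1′,6′-triacetoxy-7-hydroxy-4,7a,3′-trimethyl-7′-methylene macrocycle (6α-OAc, 7β-OH) | C=C1[C@H](OC(C)=O)CC[C@H](C)C[C@H](OC(C)=O)C2=C(C)[C@@H]3[C@H]1CC[C@]3(C)[C@@H](O)[C@@H]2OC(C)=O | target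

**Totals and risks**

Total steps: 17. Longest linear sequence: 13 (steps 1–8, then 13–17); the chain fragment takes steps 9–12.

Most likely to fail:

1. Step 15 (the proposed ring‑contractive macrocyclisation). The 12‑membered boronate complex may form too slowly against oligomerisation, or the α‑silyloxyalkyl group may migrate poorly. Fallback with known chemistry, setting out from 21 and returning at 26: oxidise the C–B bond of 21 with NaBO3·4H2O in THF/H2O, whereupon the silyl hemiacetal collapses to the seco-aldehyde F1. Close the ring by intramolecular Nozaki–Hiyama–Kishi reaction of the alkenyl iodide with the aldehyde (CrCl2, cat. NiCl2, chiral sulfonamide ligand, THF/DMF, 2 mM) to give the macrocyclic 6′-alcohol F2, which already carries the exo‑methylene. TBAF on F2 gives diol 26 and step 16 continues unchanged.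

2. Step 13 (asymmetric Ni/Cr coupling of a hindered tetrasubstituted enol triflate next to an epoxide). Ligand control at C1′ may be poor. Fallback setting out from 11 and 19 and returning at 20: a ligand‑free stoichiometric NHK coupling (CrCl2, cat. NiCl2, DMF/THF) gives the C1′-epimeric alcohols F3. Dess–Martin oxidation gives the enone F4, and CBS reduction sets C1′ by reagent control to give the (1′S)-alcohol F5. TESCl/imidazole then gives 20.

3. Step 17 (acetolysis of the vinyl epoxide). SN2′ attack at C4 or acetyl migration could compete. Fallback setting out from 27 and returning at 28: acid‑catalysed hydrolysis (cat. HClO4, THF/H2O, 0 °C) gives the 6α,7β-diol F6. Ac2O/pyridine at 0 °C then acetylates only the allylic 6‑OH, the neopentyl 7‑OH cis to the angular methyl staying free, to give 28.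

**Further compounds**

F1 | step 15 | seco-aldehyde: 21 with the C6′ CH(OTBS)Bpin terminus replaced by CHO | C=C(I)[C@@H]1CC[C@]2(C)[C@H]3O[C@H]3C([C@@H](O[Si](CC)(CC)CC)C[C@@H](C)CCC=O)=C(C)[C@H]12
F2 | step 15 | macrocyclic (6′R)-6′-alcohol: 25 with OH in place of 6′-OTBS | C=C1[C@H](O)CC[C@H](C)C[C@H](O[Si](CC)(CC)CC)C2=C(C)[C@@H]3[C@H]1CC[C@]3(C)[C@H]4O[C@@H]24
F3 | step 13 | C1′-epimeric alcohols: 20 with free 1′-OH, C1′ undefined | C=C([Si](C)(C)c1ccccc1)[C@@H]1CC[C@]2(C)[C@H]3O[C@H]3C(C(O)C[C@@H](C)CC[C@@H](O[Si](C)(C)C(C)(C)C)B3OC(C)(C)C(C)(C)O3)=C(C)[C@H]12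
F4 | step 13 | C1′ enone: 1′-oxo analogue of F3 | C=C([Si](C)(C)c1ccccc1)[C@@H]1CC[C@]2(C)[C@H]3O[C@H]3C(C(=O)C[C@@H](C)CC[C@@H](O[Si](C)(C)C(C)(C)C)B3OC(C)(C)C(C)(C)O3)=C(C)[C@H]12
F5 | step 13 | (1′S)-alcohol: 20 with free 1′-OH | C=C([Si](C)(C)c1ccccc1)[C@@H]1CC[C@]2(C)[C@H]3O[C@H]3C([C@@H](O)C[C@@H](C)CC[C@@H](O[Si](C)(C)C(C)(C)C)B3OC(C)(C)C(C)(C)O3)=C(C)[C@H]12
F6 | step 17 | 6α,7β-diol 1′,6′-diacetate | C=C1[C@H](OC(C)=O)CC[C@H](C)C[C@H](OC(C)=O)C2=C(C)[C@@H]3[C@H]1CC[C@]3(C)[C@@H](O)[C@@H]2O
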